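Ring A is cut at C1=C10 and C4–C5 (halimane numbering). Its C2-oxo-1(10)-ene is the retron of a Robinson annulation in which C4 is the β-carbon and C1 the α'-carbon of the C2 ketone. In one operation the C5 silyl enol ether of a ring B ketone (C8, C9, C13 already set) adds to C4 of methyl (E)-2-methyl-4-oxopent-2-enoate (Mukaiyama–Michael) and the methyl ketone then condenses onto C10, which creates the C4 quaternary centre and ring A. C5, a γ-CH of the enone at the ring fusion, is set last by kinetic protonation of the dienol on the face opposite the three ring methyl groups.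

Key step: step 8

Remarks on the chemistry:
- Atom labels follow halimane numbering: ring A = C1–C5 and C10, ring B = C5–C10. C4 carries a methyl and C18 (the CO2Me); C9 carries a methyl and the C11–C15 chain; C8 carries a methyl.
- "Upper face" means the face of ring B that carries the C11 chain. In the target H5 and the ester lie on it, and the three methyl groups on C4, C8 and C9 lie on the lower face.
- Assumption: in step 5 the ligand antipode that gives the (8R) centre is used.
- The stereochemical arguments for steps 8 and 9 are conformational models, not established results.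

Step 1
Reactants: 1 methyl pyruvate; 2 1-(triphenylphosphoranylidene)propan-2-one
Product: 3 methyl (E)-2-methyl-4-oxopent-2-enoate
Conditions: CH2Cl2, 25 °C
Reagents that add atoms: none
Why: Wittig olefination of the activated ketone carbonyl of 1 by the stabilised acyl ylide should give mainly the (E)-alkene (ester trans to acetyl), the more stable mesaconate-like isomer, from which the minor (Z)-isomer is removed by chromatography.

Step 2
Reactants: 4 (R)-citronellol [(3R)-3,7-dimethyloct-6-en-1-ol]
Product: 5 tert-butyl{[(3R)-3,7-dimethyloct-6-en-1-yl]oxy}dimethylsilane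
Conditions: TBSCl, imidazole, DMF, 0 → 25 °C
Reagents that add atoms: tert-butyldimethylsilyl chloride CC(C)(C)[Si](C)(C)Cl
Why: Standard silylation of the primary alcohol; the future C13 centre comes from the chiral pool and is not touched.

Step 3
Reactants: 5 tert-butyl{[(3R)-3,7-dimethyloct-6-en-1-yl]oxy}dimethylsilane
Product: 6 (4R)-6-[(tert-butyldimethylsilyl)oxy]-4-methylhexanoic acid
Conditions: RuCl3·xH2O (cat.), NaIO4, EtOAc/MeCN/H2O, 25 °C
Reagents that add atoms: sodium periodate [Na+].[O-]I(=O)(=O)=O; water O
Why: RuO4 formed in situ cleaves the trisubstituted alkene to the carboxylic acid with loss of acetone (oxidative alkene cleavage), conditions that a primary TBS ether should tolerate; no stereocentre is involved.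

Step 4
Reactants: 6 (4R)-6-[(tert-butyldimethylsilyl)oxy]-4-methylhexanoic acid
Product: 7 tert-butyl{[(3S)-5-iodo-3-methylpentyl]oxy}dimethylsilane
Conditions: PhI(OAc)2, I2, cyclohexane, hν (tungsten lamp), 80 °C
Reagents that add atoms: iodine II
Why: Photochemical iododecarboxylation (Hunsdiecker-type, through the acyl hypoiodite and a primary alkyl radical) removes the carboxyl carbon and leaves the primary iodide; the remote centre is untouched and its descriptor becomes S only because iodine changes the priorities.

Step 5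
Reactants: 8 2-methylcyclohex-2-en-1-one
Product: 10 trimethyl{[(3R)-2,3-dimethylcyclohex-1-en-1-yl]oxy}silane, via aluminium enolate 9 (not isolated)
Conditions: Me3Al, Cu(O2CC4H3S) (copper thiophene-2-carboxylate, 2 mol%), BINOL-derived phosphoramidite of bis(1-phenylethyl)amine (4 mol%), Et2O, −30 °C; then TMSOTf, THF, 0 °C
Reagents that add atoms: trimethylaluminium C[Al](C)C; trimethylsilyl trifluoromethanesulfonate C[Si](C)(C)OS(=O)(=O)C(F)(F)F
Why: Copper-catalysed asymmetric conjugate addition of the methyl group sets C8 (R) under ligand control, and O-silylation of the aluminium enolate fixes the tetrasubstituted C9=C10 enol ether regiospecifically.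

Step 6
Reactants: 10 trimethyl{[(3R)-2,3-dimethylcyclohex-1-en-1-yl]oxy}silane; 7 tert-butyl{[(3S)-5-iodo-3-methylpentyl]oxy}dimethylsilane
Product: 12 (2S,3R)-2-[(3R)-5-[(tert-butyldimethylsilyl)oxy]-3-methylpentyl]-2,3-dimethylcyclohexan-1-one, via lithium enolate 11 (not isolated)
Conditions: MeLi, THF, 0 → 25 °C; then HMPA, 7, −78 → 0 °C
Reagents that add atoms: none
Why: MeLi cleaves the Si–O bond to the regiodefined lithium enolate, which is alkylated by the primary iodide (SN2) at C9 on the face anti to the pseudoaxial C8 methyl, so that the chain is trans and the C9 methyl cis to the C8 methyl (9S).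

Step 7
Reactants: 12 (2S,3R)-2-[(3R)-5-[(tert-butyldimethylsilyl)oxy]-3-methylpentyl]-2,3-dimethylcyclohexan-1-one
Product: 13 tert-butyl{[(3R)-5-[(1S,6R)-1,6-dimethyl-2-[(trimethylsilyl)oxy]cyclohex-2-en-1-yl]-3-methylpentyl]oxy}dimethylsilane
Conditions: LiN(iPr)2, TMSCl (internal quench), THF, −78 °C; Et3N
Reagents that add atoms: chlorotrimethylsilane C[Si](C)(C)Cl
Why: Kinetic deprotonation with in situ O-silylation; C9 is quaternary, so only the C5=C10 silyl enol ether can form.

Step 8
Reactants: 13 tert-butyl{[(3R)-5-[(1S,6R)-1,6-dimethyl-2-[(trimethylsilyl)oxy]cyclohex-2-en-1-yl]-3-methylpentyl]oxy}dimethylsilane; 3 methyl (E)-2-methyl-4-oxopent-2-enoate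
Product: 15 methyl (1S,5S,6R,8aR)-5-[(3R)-5-[(tert-butyldimethylsilyl)oxy]-3-methylpentyl]-1,5,6-trimethyl-3-oxo-1,2,3,5,6,7,8,8a-octahydronaphthalene-1-carboxylate, via 1,5-diketone 14 (not isolated)
Conditions: TiCl4, CH2Cl2, −78 °C; aq. NaHCO3; then crude in PhMe, TsOH·H2O (cat.), 90 °C, Dean–Stark
Reagents that add atoms: none
Why: TiCl4 activates the ketone of 3 (the more basic carbonyl and the stronger acceptor group), the enol ether carbon C5 of 13 adds to C4 through an open transition state (Mukaiyama–Michael addition, a reaction type that tolerates β,β-disubstituted enones and builds quaternary carbons), and acid then condenses the C1 methyl ketone onto the C10 ketone with loss of water, which together is a Robinson annulation run through a silyl enol ether. Ring A closes as a 6-(enolendo)-exo-trig aldol, the only six-membered closure open to the diketone. The new quaternary C4 should be set by two elements: attack on the upper face of C5, opposite the pseudoaxial C9 methyl of the half-chair that keeps the C8 methyl equatorial, and an anti topicity in which the bulky C10 end lies between the vinylic C3–H and the ester while H5 lies beside the Ti-bound acetyl, which places the ester cis to C6 and gives (4S). C5 is thereby formed as (5R), the epimer of what the target needs; it is not relied on and is reset in step 9. The step needs addition at C4 and not at C3 of 3 (ketone against ester control) and 1,4- over 1,2-addition, both favoured by ketone-bound TiCl4 and the hindered nucleophile, and the acidic ring closure avoids retro-Michael loss of the C4 centre.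

Step 9
Reactants: 15 methyl (1S,5S,6R,8aR)-5-[(3R)-5-[(tert-butyldimethylsilyl)oxy]-3-methylpentyl]-1,5,6-trimethyl-3-oxo-1,2,3,5,6,7,8,8a-octahydronaphthalene-1-carboxylate
Product: 17 methyl (1S,5S,6R,8aS)-5-[(3R)-5-hydroxy-3-methylpentyl]-1,5,6-trimethyl-3-oxo-1,2,3,5,6,7,8,8a-octahydronaphthalene-1-carboxylate, via silyl dienol ether 16 (not isolated)
Conditions: TMSCl, NaI, Et3N, MeCN, 25 °C; then HCl (1% in MeOH), −20 → 0 °C
Reagents that add atoms: none
Why: In situ TMSI with Et3N should give the thermodynamic, fully conjugated silyl dienol ether in which C5 is sp2, and methanolic HCl then hydrolyses it, protonates the dienol at C5 axially and anti to the pseudoaxial C4 and C9 methyl groups (from the upper face, giving 5S under kinetic control, the β,γ- to α,β-enone isomerisation known from 19-nor-4-en-3-one syntheses) and removes the TBS group, so that any C5 epimer mixture from step 8 should converge on the target.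

Compound list
1 | methyl pyruvate | CC(=O)C(=O)OC | starting material
2 | 1-(triphenylphosphoranylidene)propan-2-one | CC(=O)C=P(c1ccccc1)(c1ccccc1)c1ccccc1 | starting material
3 | methyl (E)-2-methyl-4-oxopent-2-enoate | COC(=O)/C(C)=C/C(C)=O | intermediate
4 | (R)-citronellol, (3R)-3,7-dimethyloct-6-en-1-ol | CC(C)=CCC[C@@H](C)CCO | starting material
5 | tert-butyl{[(3R)-3,7-dimethyloct-6-en-1-yl]oxy}dimethylsilane | CC(C)=CCC[C@@H](C)CCO[Si](C)(C)C(C)(C)C | intermediate
6 | (4R)-6-[(tert-butyldimethylsilyl)oxy]-4-methylhexanoic acid | OC(=O)CC[C@@H](C)CCO[Si](C)(C)C(C)(C)C | intermediate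
7 | tert-butyl{[(3S)-5-iodo-3-methylpentyl]oxy}dimethylsilane | ICC[C@@H](C)CCO[Si](C)(C)C(C)(C)C | intermediate
8 | 2-methylcyclohex-2-en-1-one | CC1=CCCCC1=O | starting material
9 | dimethylaluminium (3R)-2,3-dimethylcyclohex-1-en-1-olate (aluminium enolate, not isolated) | C[Al](C)OC1=C(C)[C@H](C)CCC1 | intermediate
10 | trimethyl{[(3R)-2,3-dimethylcyclohex-1-en-1-yl]oxy}silane | C[Si](C)(C)OC1=C(C)[C@H](C)CCC1 | intermediate
11 | lithium (3R)-2,3-dimethylcyclohex-1-en-1-olate (lithium enolate, not isolated) | [Li+].[O-]C1=C(C)[C@H](C)CCC1 | intermediate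
12 | (2S,3R)-2-[(3R)-5-[(tert-butyldimethylsilyl)oxy]-3-methylpentyl]-2,3-dimethylcyclohexan-1-one | O=C1CCC[C@@H](C)[C@]1(C)CC[C@@H](C)CCO[Si](C)(C)C(C)(C)C | intermediate
13 | tert-butyl{[(3R)-5-[(1S,6R)-1,6-dimethyl-2-[(trimethylsilyl)oxy]cyclohex-2-en-1-yl]-3-methylpentyl]oxy}dimethylsilane | C[Si](C)(C)OC1=CCC[C@@H](C)[C@]1(C)CC[C@@H](C)CCO[Si](C)(C)C(C)(C)C | intermediate
14 | methyl (2S)-2-[(1S,3S,4R)-3-[(3R)-5-[(tert-butyldimethylsilyl)oxy]-3-methylpentyl]-3,4-dimethyl-2-oxocyclohexyl]-2-methyl-4-oxopentanoate (1,5-diketone, not isolated) | COC(=O)[C@@](C)(CC(C)=O)[C@@H]1CC[C@@H](C)[C@](C)(CC[C@@H](C)CCO[Si](C)(C)C(C)(C)C)C1=O | intermediate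
15 | methyl (1S,5S,6R,8aR)-5-[(3R)-5-[(tert-butyldimethylsilyl)oxy]-3-methylpentyl]-1,5,6-trimethyl-3-oxo-1,2,3,5,6,7,8,8a-octahydronaphthalene-1-carboxylate (C5 epimer of the silylated target; 4S,5R,8R,9S,13R in halimane numbering) | COC(=O)[C@@]1(C)CC(=O)C=C2[C@H]1CC[C@@H](C)[C@]2(C)CC[C@@H](C)CCO[Si](C)(C)C(C)(C)C | intermediate
16 | methyl (1S,5S,6R)-5-[(3R)-5-[(tert-butyldimethylsilyl)oxy]-3-methylpentyl]-1,5,6-trimethyl-3-[(trimethylsilyl)oxy]-1,2,5,6,7,8-hexahydronaphthalene-1-carboxylate (silyl dienol ether, not isolated) | COC(=O)[C@@]1(C)CC(O[Si](C)(C)C)=CC2=C1CC[C@@H](C)[C@]2(C)CC[C@@H](C)CCO[Si](C)(C)C(C)(C)C | intermediate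
17 | methyl (1S,5S,6R,8aS)-5-[(3R)-5-hydroxy-3-methylpentyl]-1,5,6-trimethyl-3-oxo-1,2,3,5,6,7,8,8a-octahydronaphthalene-1-carboxylate (CNP0157174.1; 4S,5S,8R,9S,13R in halimane numbering) | COC(=O)[C@@]1(C)CC(=O)C=C2[C@@H]1CC[C@@H](C)[C@]2(C)CC[C@@H](C)CCO | target

Total steps: 9. Longest linear sequence: 7 steps (from 4 through steps 2, 3, 4, 6, 7, 8 and 9).

Steps most likely to fail

1. Step 8. The conjugate addition may go to C3 (β to the ester) or to the ketone carbonyl (1,2-addition) instead of C4, or the open transition state may show low topicity so that the C4 epimer forms. The fallback sets out from 13 (with ylide 2 and commercial 1-acetoxypropan-2-one) and comes back at 15. It replaces the ester of the acceptor by a carboxyl precursor that is not an acceptor group. Wittig reaction of 2 with 1-acetoxypropan-2-one (PhMe, 90 °C) gives (E)-2-methyl-4-oxopent-2-en-1-yl acetate F1, whose only electrophilic alkene carbon is C4. The same TiCl4 addition to 13 and acidic ring closure give the 18-acetoxy enone F2. K2CO3 in MeOH frees the 18-hydroxy enone F3 with the TBS ether intact. TEMPO (cat.), NaOCl and NaClO2 oxidise it to the 18-carboxylic acid F4, and TMSCHN2 in MeOH/PhMe gives 15.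

2. Step 9. The silyl dienol ether may form incompletely or as the cross-conjugated isomer (through C3), or C5 may equilibrate after protonation, either of which leaves a C5 epimer mixture. The fallback sets out from 15 and comes back at 17. It installs the C5 hydrogen by hydrogenation in place of protonation. Chloranil (tBuOH, 80 °C) dehydrogenates 15 across C5–C6 to the linear 1(10),5-dienone F5. H2 with RhCl(PPh3)3 in PhH should saturate the C5=C6 bond from the less hindered upper face, the conjugated C1=C10 bond next to the quaternary C9 being slower, to give the (5S) TBS ether F6. HCl in MeOH then removes the silyl group to give 17.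

3. Step 6. SN2 attack of the hindered tetrasubstituted enolate on an unactivated primary iodide may be slow, which allows proton transfer between product and enolate, O-alkylation and further alkylation at C5. The fallback sets out from 7 and 10 and comes back at 12. It makes the C9–C11 bond by an aldol addition, which is much less sensitive to hindrance. Trimethylamine N-oxide in DMSO oxidises 7 to (3S)-5-[(tert-butyldimethylsilyl)oxy]-3-methylpentanal F7. Lithium enolate 11 (from 10 and MeLi) adds to it at −78 °C, again anti to the C8 methyl, to give the 11-hydroxy ketone F8 (either C11 epimer). Methyl N-(triethylammoniosulfonyl)carbamate dehydrates this to the (E)-11,12-alkene F9; C9 is quaternary, so elimination can only run toward C12. H2 over Pd/C then gives 12.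

Further compounds
F1 | step 8 | (E)-2-methyl-4-oxopent-2-en-1-yl acetate | CC(=O)OC/C(C)=C/C(C)=O
F2 | step 8 | 18-acetoxy enone, analogue of 15 with CH2OAc in place of CO2Me at C4 | CC(=O)OC[C@@]1(C)CC(=O)C=C2[C@H]1CC[C@@H](C)[C@]2(C)CC[C@@H](C)CCO[Si](C)(C)C(C)(C)C
F3 | step 8 | 18-hydroxy enone, analogue of 15 with CH2OH at C4 | OC[C@@]1(C)CC(=O)C=C2[C@H]1CC[C@@H](C)[C@]2(C)CC[C@@H](C)CCO[Si](C)(C)C(C)(C)C
F4 | step 8 | 18-carboxylic acid, analogue of 15 with CO2H at C4 | OC(=O)[C@@]1(C)CC(=O)C=C2[C@H]1CC[C@@H](C)[C@]2(C)CC[C@@H](C)CCO[Si](C)(C)C(C)(C)C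
F5 | step 9 | linear 1(10),5-dienone, 15 with a C5=C6 double bond | COC(=O)[C@@]1(C)CC(=O)C=C2C1=CC[C@@H](C)[C@]2(C)CC[C@@H](C)CCO[Si](C)(C)C(C)(C)C
F6 | step 9 | (5S) TBS ether, the silyl ether of 17 | COC(=O)[C@@]1(C)CC(=O)C=C2[C@@H]1CC[C@@H](C)[C@]2(C)CC[C@@H](C)CCO[Si](C)(C)C(C)(C)C
F7 | step 6 | (3S)-5-[(tert-butyldimethylsilyl)oxy]-3-methylpentanal | O=CC[C@@H](C)CCO[Si](C)(C)C(C)(C)C
F8 | step 6 | 11-hydroxy ketone, 12 with OH at C11 (either epimer) | O=C1CCC[C@@H](C)[C@]1(C)C(O)C[C@@H](C)CCO[Si](C)(C)C(C)(C)C
F9 | step 6 | (E)-11,12-alkene, 12 with a C11=C12 double bond | O=C1CCC[C@@H](C)[C@]1(C)/C=C/[C@@H](C)CCO[Si](C)(C)C(C)(C)C
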